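The target in these flasks is read in all its forms, but the question is about the part free in solution at the end, across four charges of protic impurity.

| setting | noon | spring | blue | grey | amber | ochre |
|---|---|---|---|---|---|---|
| starting material | 20 mM | 20 mM | 20 mM | 20 mM | 20 mM | 20 mM |
| protic impurity | 1.4 mM | 12 mM | 1.20 mM | 2.50 mM | 5.00 mM | 10.0 mM |
| remark | run made earlier | run made earlier |  |  |  |  |
| time |  |  | 8.0 min | 8.0 min | 8.0 min | 8.0 min |

- noon (time / min: target / %, starting material / %): 0.833: 21, 26; 1.50: 40, 12; 2.50: 53, 0; 3.00: 52, 1; 4.00: 56, 0; 5.00: 52, 1; 6.00: 51, 0
- spring (time / min: target / %, starting material / %): 0.333: 6, 59; 0.833: 21, 23; 1.50: 35, 8; 2.50: 47, 2; 3.00: 47, 3; 4.00: 49, 2; 6.00: 44, 0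

(each reading ± 1.5 percentage points)

- [target] (only what is free in solution) at the end for blue, grey, amber, ochre, in this order
- the course of these numbers from the first flask to the last (rises, then falls / rises all the way / falls all the way / falls, then rises / hardly changes)

- a reading or a percentage of target counts all its forms, free or not
- the concentration of target that is asked is that of its free form alone
- "hardly changes" means that all values lie within two and a half points (for a concentration: within two and a half percent of the largest)

Two chemists start from the same plateau. From 2.50 min on, the noon readings of target average 52.8 % of the charge and the spring readings 46.8 %, so the spring run stands 6 percentage points lower, against a scatter of 1.5 points per reading. Spring also holds more protic impurity, by 53.0 % of the starting material charged. Dividing one by the other gives 0.114. This is the impurity toll, the fraction of the charge of target lost per fraction of impurity charged. It is a small correction to a large number. Reckoned from noon, it puts the total target at 52.9 % for blue and 47.9 % for ochre.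

Here they part. The first chemist made the forecast, 10.7 mM, 10.5 mM, 10.2 mM and 9.6 mM, a course that falls all the way, on the view “so I take free to be about total”.

The second answers that a reading counting every form cannot show how much is free. She takes free target as the lesser of the total and a ceiling. If that ceiling stands under ochre's 47.9 %, the toll comes out of the undissolved part and the row stays flat. These readings give her no height for the ceiling, so she commits to the shape and to a level under 47.9 %.

The flasks give 1.90 mM, 1.90 mM, 1.90 mM and 1.90 mM, which hardly changes, at 9.50 % of the charge.

    starting material + protic impurity → quenched substrate (k = 0.376 M⁻¹ s⁻¹)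
    starting material → intermediate (k = 0.0256 s⁻¹)
    intermediate ⇌ isomer of the product A (K = 21.0, k = 0.00842 s⁻¹)
    intermediate ⇌ target (K = 1.90, k = 0.0175 s⁻¹)
    target ⇌ isomer of the product B (K = 1.30, k = 0.00207 s⁻¹)
    crystals ⇌ target, rate k6*(cs6 - [target]) while solid is left; crystals form when [target] > cs6 (solubility = 1.90 mM, k = 1.58 s⁻¹)

Blue shows the largest single effect on its free target, how little target dissolves: without that ceiling, the solubility limit, blue's free target at the end is 3.18 mM instead of 1.90 mM. The toll lands on the crystals: at 4.00 min, ochre's 47.9 % less the ceiling leaves 38.4 %, with crystals at 38.3 %, and blue's 52.9 % leaves 43.4 %, with crystals at 44.8 %. The first chemist's view holds later: at 80.0 min, crystals stand at 0 % in blue and 0 % in ochre, and target falls from 7.31 % in blue to 6.51 % in ochre.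

(The readings are simulated from invented constants; the scatter is artificial.)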